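**Plan**

- Labels: oxolane O1–C2(OAc)–C3–C4–C5H2; Cα = CH(OAc)CO2Me on C4; C1′ = quaternary azulene carbon on C3. Cuts: (a) the C2–OAc/ester pair, traced back to a C2–C(=O) bond that the target does not contain; (b) O1–C2; (c) C1′–C3.
- Enabling feature: C2 and the ester carbon are 1,5-related along C2–C3–C4–Cα–C(=O), so they can be tied into a cyclopentanone. There C5–O and the α-chloro carbon C2 sit 1,3-cis (5-exo-tet closure to a 2-oxabicyclo[2.2.1]heptanone), and the cis C3/C4 relation of the oxolane is simply trans on the carbocycle.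
- Forward: cyclohexenone → cis-hydrindanone (five-membered ring) → ring expansion to the seven-membered ring → tertiary oxalate; separately a chlorocyclopentenone from cyclopentadienide; radical union (C1′–C3); then the oxolane is closed last, and the temporary C2–C(=O) bond is excised by Baeyer–Villiger oxidation and methanolysis.
- Stereochemistry: C3a by Cu-catalysed asymmetric conjugate addition, C8a by tether-enforced cis closure; C4 and Cα by asymmetric hydroboration and Mitsunobu inversion; C1′ and C3 in the stereoconvergent radical addition (convex face, anti to the acceptor substituents); C2 in the last acetylation (anti to both neighbours).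

Key step: step 15

Assumption: hydroboration of the silyloxymethyl cyclopentadiene 15 with (−)-Ipc2BH is taken to follow the facial sense known for alkoxymethyl cyclopentadienes (trans, 1S,2R).

Step 1
Reactants: 1 4,4-dimethylcyclohex-2-en-1-one; 2 (4-bromobut-1-yn-1-yl)trimethylsilane
Product: 4 {[(3R)-4,4-dimethyl-3-[4-(trimethylsilyl)but-3-yn-1-yl]cyclohex-1-en-1-yl]oxy}tri(propan-2-yl)silane, via Grignard reagent 3 (not isolated)
Conditions: 2, Mg, THF; then 1, CuBr·SMe2 (5 mol%), Josiphos-type ferrocenyl diphosphine (6 mol%, enantiomer giving 3R), t-BuOMe, −75 °C; then TIPSOTf, DMPU, −75 °C → rt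
Reagents that add atoms: triisopropylsilyl trifluoromethanesulfonate, CC(C)[Si](OS(=O)(=O)C(F)(F)F)(C(C)C)C(C)C
Why: Copper-catalysed asymmetric conjugate addition of a Grignard reagent should set the future ring-fusion centre C3a under ligand control, and O-silylation of the magnesium enolate fixes the enol ether on the side needed for the next ring closure.

Step 2
Reactants: 4 silyl enol ether with TMS-alkyne
Product: 5 {[(3R)-3-(but-3-yn-1-yl)-4,4-dimethylcyclohex-1-en-1-yl]oxy}tri(propan-2-yl)silane
Conditions: K2CO3 (cat.), MeOH/THF, 0 °C → rt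
Reagents that add atoms: none
Why: Base-catalysed methanolysis of the alkynyl C–Si bond (protiodesilylation) should free the terminal alkyne while the hindered TIPS enol ether survives.

Step 3
Reactants: 5 terminal alkyne enol ether
Product: 6 (3aR,7aR)-7,7-dimethyl-3-methylideneoctahydro-4H-inden-4-one
Conditions: Ph3PAuCl (10 mol%), AgBF4 (10 mol%), CH2Cl2/MeOH 10:1, 40 °C
Reagents that add atoms: none
Why: Gold(I)-catalysed 5-exo-dig carbocyclisation of the silyl enol ether onto the alkyne (Conia-ene type) should form the cyclopentane with its exocyclic methylene; the three-carbon tether can only reach the enol ether face on which it sits, so the fusion is cis.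

Step 4
Reactants: 6 cis-hydrindanone
Product: 8 (3aR,8aR)-8,8-dimethyl-3-methylideneoctahydroazulen-4(1H)-one, via α-silyl ketone 7 (not isolated)
Conditions: TMSCHN2, BF3·OEt2, CH2Cl2, −78 → −40 °C; then 1 M HCl
Reagents that add atoms: (trimethylsilyl)diazomethane, C[Si](C)(C)C=[N+]=[N-]
Why: Lewis acid-promoted diazoalkane ring expansion (Tiffeneau–Demjanov type) should insert the carbon on the less substituted CH2 side, keeping the carbonyl next to the ring fusion; the α-silyl ketone is protodesilylated on acidic work-up.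

Step 5
Reactants: 8 methylidene hydroazulenone
Product: 9 (3aR,8aR)-3-hydroxy-3,8,8-trimethyloctahydroazulen-4(1H)-one (C3 epimers)
Conditions: Mn(dpm)3 (cat.), PhSiH3, O2 (1 atm), i-PrOH/CH2Cl2, 0 °C
Reagents that add atoms: dioxygen, O=O
Why: Mukaiyama hydration (metal hydride hydrogen-atom transfer, O2 trapping) should hydrate the 1,1-disubstituted alkene in the Markovnikov sense; the carbinol configuration is immaterial because this carbon becomes a radical in step 14.

Step 6
Reactants: 9 hydroxy ketone
Product: 10 (3aR,8aS)-1,4,4-trimethyl-8-methylidenedecahydroazulen-1-ol (C1 epimers)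
Conditions: Ph3PCH3Br, KOt-Bu, THF/toluene, 0 → 70 °C
Reagents that add atoms: methyltriphenylphosphonium bromide, C[P+](c1ccccc1)(c1ccccc1)c1ccccc1.[Br-]
Why: Wittig methylenation of the hindered ketone should install the exocyclic methylene; the ylide is too weak a base to deprotonate the tertiary alcohol to any extent, which limits retro-aldol cleavage.

Step 7
Reactants: 10 tertiary alcohol
Product: 11 methyl (3aR,8aS)-1,4,4-trimethyl-8-methylidenedecahydroazulen-1-yl oxalate
Conditions: ClCOCO2Me, Et3N, DMAP (cat.), CH2Cl2, 0 °C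
Reagents that add atoms: methyl chlorooxoacetate, COC(=O)C(=O)Cl
Why: DMAP-catalysed acylation with the highly electrophilic oxalyl monochloride should esterify even this hindered tertiary alcohol.

Step 8
Reactants: 11 methyl oxalate
Product: 12 cesium 2-oxo-2-{[(3aR,8aS)-1,4,4-trimethyl-8-methylidenedecahydroazulen-1-yl]oxy}acetate
Conditions: CsOH·H2O (1.0 equiv), THF/H2O, rt
Reagents that add atoms: cesium hydroxide, [Cs+].[OH-]
Why: Saponification with one equivalent of hydroxide should cleave only the unhindered methyl ester of the mixed oxalate and give the bench-stable radical precursor.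

Step 9
Reactants: 13 sodium cyclopentadienide; 14 (chloromethoxy)tri(propan-2-yl)silane
Product: 17 (1S,2R)-2-({[tri(propan-2-yl)silyl]oxy}methyl)cyclopent-3-en-1-ol, via silyloxymethylcyclopentadiene 15 (not isolated), via trialkylborane 16 (not isolated)
Conditions: THF, −60 °C; then (−)-Ipc2BH, −60 → 0 °C; then NaOH, H2O2, 0 °C → rt
Reagents that add atoms: hydrogen peroxide, OO
Why: C-alkylation of cyclopentadienide at low temperature (before 1,5-hydrogen shifts), then asymmetric hydroboration with Ipc2BH anti to the substituent and oxidation with retention, should give the trans alcohol with reagent-controlled absolute configuration.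

Step 10
Reactants: 17 trans cyclopentenol
Product: 18 (1R,2R)-2-({[tri(propan-2-yl)silyl]oxy}methyl)cyclopent-3-en-1-yl acetate
Conditions: AcOH, PPh3, DIAD, toluene, 0 °C → rt
Reagents that add atoms: acetic acid, CC(=O)O
Why: Mitsunobu esterification proceeds with inversion, so it should give the cis acetate, which is already the Cα acetate of the target.

Step 11
Reactants: 18 cis acetate
Product: 19 (1S,5R)-2-hydroxy-5-({[tri(propan-2-yl)silyl]oxy}methyl)cyclopent-3-en-1-yl acetate (C2 epimers)
Conditions: SeO2 (cat.), t-BuOOH, CH2Cl2, rt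
Reagents that add atoms: tert-butyl hydroperoxide, CC(C)(C)OO
Why: Selenium dioxide allylic hydroxylation (ene reaction then [2,3]-shift) leaves the alkene in place and should prefer the allylic CH2 over the allylic CH.

Step 12
Reactants: 19 allylic alcohol
Product: 20 (1S,5R)-2-oxo-5-({[tri(propan-2-yl)silyl]oxy}methyl)cyclopent-3-en-1-yl acetate
Conditions: MnO2, CH2Cl2, rt
Reagents that add atoms: none
Why: Manganese dioxide oxidation of the allylic alcohol should give the enone under neutral conditions that do not epimerise the acetoxy carbon.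

Step 13
Reactants: 20 enone
Product: 21 (1S,5R)-3-chloro-2-oxo-5-({[tri(propan-2-yl)silyl]oxy}methyl)cyclopent-3-en-1-yl acetate
Conditions: PhICl2, pyridine, CH2Cl2, 0 °C → rt
Reagents that add atoms: (dichloroiodo)benzene, ClI(Cl)c1ccccc1
Why: α-Chlorination of the enone by chlorine addition and pyridine-mediated loss of HCl should give the 2-chloro enone; the chlorine raises acceptor reactivity and later serves as the leaving group at C2.

Step 14
Reactants: 12 cesium oxalate; 21 chloro enone
Product: 22 (1S,2R,3R)-4-chloro-5-oxo-2-({[tri(propan-2-yl)silyl]oxy}methyl)-3-[(1R,3aR,8aS)-1,4,4-trimethyl-8-methylidenedecahydroazulen-1-yl]cyclopentyl acetate (C4 epimers)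
Conditions: Ir[dF(CF3)ppy]2(dtbbpy)PF6 (1 mol%), H2O (10 equiv), DME/DMF 3:1, blue LEDs, rt → 40 °C
Reagents that add atoms: none
Why: Photoredox decarboxylative Giese addition: oxidation of the oxalate and loss of two CO2 give the tertiary radical, which should add to the β-carbon from its convex face (anti to the seven-membered ring, so both carbinol epimers converge) and anti to the two cis substituents of the acceptor, setting C1′ and C3.

Step 15
Reactants: 22 α-chloro ketone
Product: 24 (1R,4R,5S,7R)-6-oxo-7-[(1R,3aR,8aS)-1,4,4-trimethyl-8-methylidenedecahydroazulen-1-yl]-2-oxabicyclo[2.2.1]heptan-5-yl acetate, via hydroxy chloro ketone 23 (not isolated)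
Conditions: TBAF, THF, 0 °C → rt
Reagents that add atoms: none
Why: Fluoride cleaves the primary silyl ether and the liberated C5 oxygen displaces chloride at C2 by intramolecular SN2 (Williamson-type etherification of an α-halo ketone, 5-exo-tet), closing the oxolane O1–C2–C3–C4–C5 inside a 2-oxabicyclo[2.2.1]heptan-6-one while the temporary C2–C(=O) bond is still in place. The closest known reaction type is the base-mediated cyclisation of hydroxy α-halo ketones to cyclic ethers, made easy here because the cyclopentanone holds C5–O and C2 in a 1,3-cis relation. The only new stereocentre, C2, is set by inversion and by the bridge geometry: only the epimer with chlorine anti to the CH2O arm can close, and the two C2 epimers of 22 interconvert by enolisation, so the step is stereoconvergent. The step needs O-alkylation to outrun E2 loss of HCl, 1,3-acetyl migration and epimerisation at the acetoxy carbon. What secures this is that the attack runs on the ring face opposite the bulky azulenyl group, that a migrated acetyl can only return through the C5 alkoxide (the only species that cyclises), and that in the bicycle the endo acetate, remote from the syn C7 substituent, should be the favoured epimer.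

Step 16
Reactants: 24 bridged keto ether
Product: 25 (1S,4S,5R,8R)-3-oxo-8-[(1R,3aR,8aS)-1,4,4-trimethyl-8-methylidenedecahydroazulen-1-yl]-2,7-dioxabicyclo[3.2.1]octan-4-yl acetate
Conditions: Me3SiOOSiMe3, TMSOTf (cat.), CH2Cl2, −40 → −20 °C
Reagents that add atoms: bis(trimethylsilyl) peroxide, C[Si](C)(C)OO[Si](C)(C)C
Why: Baeyer–Villiger oxidation with a silyl peroxide (no peracid, so the exocyclic alkene should not be epoxidised); the bridgehead α-alkoxy carbon C2 should migrate with retention in preference to the α-acetoxy carbon, inserting oxygen between C2 and the carbonyl and so excising the temporary C–C bond.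

Step 17
Reactants: 25 lactone acetal
Product: 26 methyl (2S)-2-(acetyloxy)-2-[(3R,4R)-5-hydroxy-4-[(1R,3aR,8aS)-1,4,4-trimethyl-8-methylidenedecahydroazulen-1-yl]oxolan-3-yl]acetate (anomers)
Conditions: MeOH, Et3N (cat.), 0 °C → rt
Reagents that add atoms: methanol, CO
Why: Base-catalysed methanolysis of the acylal-type lactone (acyl–oxygen cleavage with a hemiacetal oxide as leaving group) should give the methyl ester and the lactol much faster than it touches the ordinary acetate.

Step 18
Reactants: 26 lactol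
Product: 27 methyl (2S)-2-(acetyloxy)-2-[(3R,4R,5R)-5-(acetyloxy)-4-[(1R,3aR,8aS)-1,4,4-trimethyl-8-methylidenedecahydroazulen-1-yl]oxolan-3-yl]acetate
Conditions: Ac2O, pyridine, DMAP (cat.), CH2Cl2, 0 °C
Reagents that add atoms: acetic anhydride, CC(=O)OC(C)=O
Why: Acetylation of the equilibrating lactol anomers should take place on the face anti to both the C3 and C4 substituents and give the 2,3-trans anomeric acetate; the Cα oxygen is already acetylated, so no isomeric lactol can form.

**Compound list**

1 | 4,4-dimethylcyclohex-2-en-1-one | CC1(C)CCC(=O)C=C1 | starting material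
2 | (4-bromobut-1-yn-1-yl)trimethylsilane | C[Si](C)(C)C#CCCBr | starting material
3 | [4-(trimethylsilyl)but-3-yn-1-yl]magnesium bromide | C[Si](C)(C)C#CCC[Mg]Br | intermediate
4 | {[(3R)-4,4-dimethyl-3-[4-(trimethylsilyl)but-3-yn-1-yl]cyclohex-1-en-1-yl]oxy}tri(propan-2-yl)silane | CC(C)[Si](OC1=C[C@@H](CCC#C[Si](C)(C)C)C(C)(C)CC1)(C(C)C)C(C)C | intermediate
5 | {[(3R)-3-(but-3-yn-1-yl)-4,4-dimethylcyclohex-1-en-1-yl]oxy}tri(propan-2-yl)silane | CC(C)[Si](OC1=C[C@@H](CCC#C)C(C)(C)CC1)(C(C)C)C(C)C | intermediate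
6 | (3aR,7aR)-7,7-dimethyl-3-methylideneoctahydro-4H-inden-4-one | O=C1CCC(C)(C)[C@@H]2CCC(=C)[C@H]12 | intermediate
7 | (3aR,8aR)-8,8-dimethyl-3-methylidene-5-(trimethylsilyl)octahydroazulen-4(1H)-one (C5 epimers) | O=C1C([Si](C)(C)C)CCC(C)(C)[C@@H]2CCC(=C)[C@H]12 | intermediate
8 | (3aR,8aR)-8,8-dimethyl-3-methylideneoctahydroazulen-4(1H)-one | O=C1CCCC(C)(C)[C@@H]2CCC(=C)[C@H]12 | intermediate
9 | (3aR,8aR)-3-hydroxy-3,8,8-trimethyloctahydroazulen-4(1H)-one (C3 epimers) | O=C1CCCC(C)(C)[C@@H]2CCC(C)(O)[C@H]12 | intermediate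
10 | (3aR,8aS)-1,4,4-trimethyl-8-methylidenedecahydroazulen-1-ol (C1 epimers) | C=C1CCCC(C)(C)[C@@H]2CCC(C)(O)[C@H]12 | intermediate
11 | methyl (3aR,8aS)-1,4,4-trimethyl-8-methylidenedecahydroazulen-1-yl oxalate (C1 epimers) | C=C1CCCC(C)(C)[C@@H]2CCC(C)(OC(=O)C(=O)OC)[C@H]12 | intermediate
12 | cesium 2-oxo-2-{[(3aR,8aS)-1,4,4-trimethyl-8-methylidenedecahydroazulen-1-yl]oxy}acetate (C1 epimers) | C=C1CCCC(C)(C)[C@@H]2CCC(C)(OC(=O)C(=O)[O-])[C@H]12.[Cs+] | intermediate
13 | sodium cyclopentadienide | [Na+].c1cc[cH-]c1 | starting material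
14 | (chloromethoxy)tri(propan-2-yl)silane | CC(C)[Si](OCCl)(C(C)C)C(C)C | starting material
15 | [(cyclopenta-2,4-dien-1-yl)methoxy]tri(propan-2-yl)silane | CC(C)[Si](OCC1C=CC=C1)(C(C)C)C(C)C | intermediate
16 | bis(isopinocampheyl)borane adduct of 15, boron trans to the CH2O arm (boron in place of the hydroxyl of 17) | B([C@H]1CC=C[C@@H]1CO[Si](C(C)C)(C(C)C)C(C)C)([C@@H]1C[C@@H]2C[C@H]([C@H]1C)C2(C)C)[C@@H]1C[C@@H]2C[C@H]([C@H]1C)C2(C)C | intermediate
17 | (1S,2R)-2-({[tri(propan-2-yl)silyl]oxy}methyl)cyclopent-3-en-1-ol | O[C@H]1CC=C[C@@H]1CO[Si](C(C)C)(C(C)C)C(C)C | intermediate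
18 | (1R,2R)-2-({[tri(propan-2-yl)silyl]oxy}methyl)cyclopent-3-en-1-yl acetate | CC(=O)O[C@@H]1CC=C[C@@H]1CO[Si](C(C)C)(C(C)C)C(C)C | intermediate
19 | (1S,5R)-2-hydroxy-5-({[tri(propan-2-yl)silyl]oxy}methyl)cyclopent-3-en-1-yl acetate (C2 epimers) | CC(=O)O[C@@H]1C(O)C=C[C@@H]1CO[Si](C(C)C)(C(C)C)C(C)C | intermediate
20 | (1S,5R)-2-oxo-5-({[tri(propan-2-yl)silyl]oxy}methyl)cyclopent-3-en-1-yl acetate | CC(=O)O[C@@H]1C(=O)C=C[C@@H]1CO[Si](C(C)C)(C(C)C)C(C)C | intermediate
21 | (1S,5R)-3-chloro-2-oxo-5-({[tri(propan-2-yl)silyl]oxy}methyl)cyclopent-3-en-1-yl acetate | CC(=O)O[C@@H]1C(=O)C(Cl)=C[C@@H]1CO[Si](C(C)C)(C(C)C)C(C)C | intermediate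
22 | (1S,2R,3R)-4-chloro-5-oxo-2-({[tri(propan-2-yl)silyl]oxy}methyl)-3-[(1R,3aR,8aS)-1,4,4-trimethyl-8-methylidenedecahydroazulen-1-yl]cyclopentyl acetate (C4 epimers) | C=C1CCCC(C)(C)[C@@H]2CC[C@@](C)([C@@H]3C(Cl)C(=O)[C@@H](OC(C)=O)[C@H]3CO[Si](C(C)C)(C(C)C)C(C)C)[C@H]12 | intermediate
23 | (1S,2R,3R)-4-chloro-2-(hydroxymethyl)-5-oxo-3-[(1R,3aR,8aS)-1,4,4-trimethyl-8-methylidenedecahydroazulen-1-yl]cyclopentyl acetate (C4 epimers) | C=C1CCCC(C)(C)[C@@H]2CC[C@@](C)([C@@H]3C(Cl)C(=O)[C@@H](OC(C)=O)[C@H]3CO)[C@H]12 | intermediate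
24 | (1R,4R,5S,7R)-6-oxo-7-[(1R,3aR,8aS)-1,4,4-trimethyl-8-methylidenedecahydroazulen-1-yl]-2-oxabicyclo[2.2.1]heptan-5-yl acetate | C=C1CCCC(C)(C)[C@@H]2CC[C@@](C)([C@@H]3[C@H]4OC[C@@H]3[C@H](OC(C)=O)C4=O)[C@H]12 | intermediate
25 | (1S,4S,5R,8R)-3-oxo-8-[(1R,3aR,8aS)-1,4,4-trimethyl-8-methylidenedecahydroazulen-1-yl]-2,7-dioxabicyclo[3.2.1]octan-4-yl acetate | C=C1CCCC(C)(C)[C@@H]2CC[C@@](C)([C@@H]3[C@H]4OC[C@@H]3[C@H](OC(C)=O)C(=O)O4)[C@H]12 | intermediate
26 | methyl (2S)-2-(acetyloxy)-2-[(3R,4R)-5-hydroxy-4-[(1R,3aR,8aS)-1,4,4-trimethyl-8-methylidenedecahydroazulen-1-yl]oxolan-3-yl]acetate (anomers) | C=C1CCCC(C)(C)[C@@H]2CC[C@@](C)([C@@H]3C(O)OC[C@@H]3[C@H](OC(C)=O)C(=O)OC)[C@H]12 | intermediate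
27 | methyl (2S)-2-(acetyloxy)-2-[(3R,4R,5R)-5-(acetyloxy)-4-[(1R,3aR,8aS)-1,4,4-trimethyl-8-methylidenedecahydroazulen-1-yl]oxolan-3-yl]acetate | C=C1CCCC(C)(C)[C@@H]2CC[C@@](C)([C@@H]3[C@@H](OC(C)=O)OC[C@@H]3[C@H](OC(C)=O)C(=O)OC)[C@H]12 | target

**Step count and risks**

Total: 18 steps. Longest linear sequence: 13 steps (steps 1–8, then 14–18, from 1); the acceptor branch (steps 9–13) is 5 steps.

Steps most likely to fail:

1. Step 15 (oxolane closure). Elimination of HCl, acetyl migration or epimerisation at the acetoxy carbon may outpace the intramolecular displacement. Fallback: close the ring as a lactol after cleaving the temporary ring rather than before. From 22, reductive silylation of the α-chloro ketone (Zn, TMSCl) should give the regiodefined trimethylsilyl enol ether F1. Rubottom oxidation (dimethyldioxirane, 1 equiv, −78 °C) should give the α-hydroxy ketone F2, and HF·pyridine the primary alcohol F3. Pb(OAc)4 in MeOH/benzene (Criegee-type ketol cleavage) would then turn the ketone carbon into the methyl ester and the carbinol carbon into the aldehyde, which the C5 hydroxyl captures; the route is rejoined at 26.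

2. Step 16 (Baeyer–Villiger). Addition of the peroxide to the carbonyl, shielded by the syn azulenyl group, may be too slow, or the Lewis acid may attack the exocyclic alkene. Fallback: alkoxy-radical β-fragmentation instead of peroxide insertion. From 24, NaBH4 should give the bridged alcohol F4. PhI(OAc)2/I2 under visible light would generate the alkoxy radical, whose scission towards the oxygen-stabilised C2 radical, oxidation and capture by acetate should give the acetoxy acetal aldehyde F5. Pinnick oxidation would give the acid F6, and TMSCHN2 returns the route at 27.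

3. Step 4 (ring expansion). The ring-fusion carbon may migrate instead of the CH2, or the Lewis acid may move the β,γ-alkene into conjugation. Fallback: regiospecific Saegusa–Ito expansion. From 6, LDA/TMSCl should give the kinetic enol ether F7 (away from the ring fusion), and Et2Zn/CH2I2 the siloxycyclopropane F8. FeCl3 would open it to the β-chloro ketone F9, NaOAc would give the cycloheptenone F10, and conjugate reduction with Stryker's reagent returns the route at 8.

Further compounds
F1 | step 15 | trimethylsilyl enol ether from 22 (C(OSiMe3)=CH in place of C(=O)–CHCl; other centres as in 22) | C=C1CCCC(C)(C)[C@@H]2CC[C@@](C)([C@@H]3C=C(O[Si](C)(C)C)[C@@H](OC(C)=O)[C@H]3CO[Si](C(C)C)(C(C)C)C(C)C)[C@H]12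
F2 | step 15 | α-hydroxy ketone (OH in place of Cl of 22; carbinol epimers) | C=C1CCCC(C)(C)[C@@H]2CC[C@@](C)([C@@H]3C(O)C(=O)[C@@H](OC(C)=O)[C@H]3CO[Si](C(C)C)(C(C)C)C(C)C)[C@H]12
F3 | step 15 | α-hydroxy ketone with free hydroxymethyl group (desilylated F2) | C=C1CCCC(C)(C)[C@@H]2CC[C@@](C)([C@@H]3C(O)C(=O)[C@@H](OC(C)=O)[C@H]3CO)[C@H]12
F4 | step 16 | 6-hydroxy-2-oxabicyclo[2.2.1]heptan-5-yl acetate from reduction of 24 (carbinol epimers) | C=C1CCCC(C)(C)[C@@H]2CC[C@@](C)([C@@H]3[C@H]4OC[C@@H]3[C@H](OC(C)=O)C4O)[C@H]12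
F5 | step 16 | (2S)-2-(acetyloxy)-2-[(3R,4R,5R)-5-(acetyloxy)-4-(azulenyl)oxolan-3-yl]acetaldehyde (azulenyl group as in 27) | C=C1CCCC(C)(C)[C@@H]2CC[C@@](C)([C@@H]3[C@@H](OC(C)=O)OC[C@@H]3[C@H](OC(C)=O)C=O)[C@H]12
F6 | step 16 | carboxylic acid corresponding to 27 (CO2H in place of CO2Me) | C=C1CCCC(C)(C)[C@@H]2CC[C@@](C)([C@@H]3[C@@H](OC(C)=O)OC[C@@H]3[C@H](OC(C)=O)C(=O)O)[C@H]12
F7 | step 4 | kinetic trimethylsilyl enol ether of 6 (C4=C5 enol ether) | C[Si](C)(C)OC1=CCC(C)(C)[C@@H]2CCC(=C)[C@H]12
F8 | step 4 | siloxycyclopropane from F7 (cyclopropane epimers) | C[Si](C)(C)OC12CC1CC(C)(C)[C@@H]3CCC(=C)[C@H]23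
F9 | step 4 | (3aR,8aR)-6-chloro-8,8-dimethyl-3-methylideneoctahydroazulen-4(1H)-one (C6 epimers) | O=C1CC(Cl)CC(C)(C)[C@@H]2CCC(=C)[C@H]12
F10 | step 4 | (3aR,8aR)-8,8-dimethyl-3-methylidene-2,3,3a,7,8,8a-hexahydroazulen-4(1H)-one | O=C1C=CCC(C)(C)[C@@H]2CCC(=C)[C@H]12
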